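**Plan**

- Retrosynthesis: the C7=C8 enal bond on ring A is cut first (Wittig), C9'–OH is traced back to a vinyl group on C8', then the O4–C8' bond of the dioxane ring is cut (palladium allyl closure), then the inner alkene of the allylic carbonate (cross-metathesis), and last the O5–C7' ether bond (iridium allylic etherification).
- Forward: 5-hydroxyvanillin with O4 masked and a guaiacyl cinnamyl carbonate are joined at O5–C7', the chain is lengthened by one CH2O unit, and the dioxane ring, the only ring made, closes at O4–C8'. The vinyl group then becomes CH2OH and the ring A aldehyde becomes the enal.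
- Enabling feature: C8' carries the ring oxygen O4 and the one-carbon arm C9'. With C9' held as part of a vinyl group, C8' is the inner terminus of an allyl unit next to the already fixed C7', placed so that the O4 phenol closes a six-membered ring.
- Stereochemistry: C7' is set by the chiral iridium catalyst; C8' is set trans to it by the existing C7' centre, reinforced by the palladium ligand. Neither centre is touched afterwards.

Key step: step 9

Locants: ring A is the 5-hydroxyvanillin ring (O4 para to the C1 side chain, O5 meta); the guaiacyl unit is primed, with C7' aryl-bearing, C8' and C9'. In benzodioxine names C2 = C8' and C3 = C7'.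

Assumption: the (Ra,Rc,Rc) phosphoramidite is taken to give the (R) ether 8; if this sense of induction proves opposite, the antipodal ligand is used and nothing else changes. The DACH-phenyl ligand enantiomer is chosen to be matched to the trans closure.

**Route**

Step 1
Reactants: 1 5-hydroxyvanillin (3,4-dihydroxy-5-methoxybenzaldehyde)
Product: 2 3-hydroxy-5-methoxy-4-{[2-(trimethylsilyl)ethoxy]methoxy}benzaldehyde
Conditions: SEMCl (1.05 equiv), Li2CO3 (1.0 equiv), DMF, rt
Reagents that add atoms: 2-(trimethylsilyl)ethoxymethyl chloride (SEMCl), C[Si](C)(C)CCOCCl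
Why: Williamson-type O-alkylation under mono-deprotonation: the 4-OH para to the formyl group is the more acidic phenol, so one equivalent of weak base should place the acetal-type SEM group on O4, where it cannot migrate to O5 under later basic conditions.

Step 2
Reactants: 3 methyl ferulate
Product: 4 methyl (2E)-3-[3-methoxy-4-(methoxymethoxy)phenyl]prop-2-enoate
Conditions: MOMCl (1.5 equiv), i-Pr2NEt (1.5 equiv), CH2Cl2, 0 °C to rt
Reagents that add atoms: chloromethyl methyl ether (MOMCl), COCCl
Why: Standard MOM etherification of a phenol, which removes the competing nucleophile and gives a group stable to base, fluoride, ruthenium, palladium, periodate and hydride.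

Step 3
Reactants: 4 methyl (2E)-3-[3-methoxy-4-(methoxymethoxy)phenyl]prop-2-enoate
Product: 5 (2E)-3-[3-methoxy-4-(methoxymethoxy)phenyl]prop-2-en-1-ol
Conditions: i-Bu2AlH (2.5 equiv), CH2Cl2, −78 to 0 °C; aq. potassium sodium tartrate
Reagents that add atoms: none
Why: 1,2-Reduction of an enoate by i-Bu2AlH at low temperature should give the allylic alcohol without conjugate reduction and leave the aryl MOM ether intact.

Step 4
Reactants: 5 (2E)-3-[3-methoxy-4-(methoxymethoxy)phenyl]prop-2-en-1-ol
Product: 6 (2E)-3-[3-methoxy-4-(methoxymethoxy)phenyl]prop-2-en-1-yl methyl carbonate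
Conditions: ClCO2Me (1.2 equiv), pyridine, CH2Cl2, 0 °C
Reagents that add atoms: methyl chloroformate, COC(=O)Cl
Why: O-acylation of the primary allylic alcohol installs the carbonate leaving group that iridium allyl chemistry requires.

Step 5
Reactants: 2 3-hydroxy-5-methoxy-4-{[2-(trimethylsilyl)ethoxy]methoxy}benzaldehyde; 6 (2E)-3-[3-methoxy-4-(methoxymethoxy)phenyl]prop-2-en-1-yl methyl carbonate
Product: 8 3-methoxy-5-({(1R)-1-[3-methoxy-4-(methoxymethoxy)phenyl]prop-2-en-1-yl}oxy)-4-{[2-(trimethylsilyl)ethoxy]methoxy}benzaldehyde, via sodium aryloxide 7 (not isolated)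
Conditions: 2 (1.3 equiv), NaH (1.3 equiv), THF, 0 °C; then 6, [Ir(cod)Cl]2 (2 mol%), (Ra,Rc,Rc)-O,O'-(1,1'-binaphthyl-2,2'-diyl)-N,N-bis(1-phenylethyl)phosphoramidite (4 mol%), THF, 50 °C
Reagents that add atoms: none
Why: Iridium-catalysed asymmetric allylic etherification: the cyclometalated iridium phosphoramidite ionises the cinnamyl carbonate and the aryloxide attacks the aryl-bearing allyl terminus, so the branched O5–C7' ether should form with the ligand fixing the face of attack; the centre is (R) here and becomes 7'S after ring closure only through a change in CIP priorities.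

Step 6
Reactants: 8 3-methoxy-5-({(1R)-1-[3-methoxy-4-(methoxymethoxy)phenyl]prop-2-en-1-yl}oxy)-4-{[2-(trimethylsilyl)ethoxy]methoxy}benzaldehyde
Product: 9 4-hydroxy-3-methoxy-5-({(1R)-1-[3-methoxy-4-(methoxymethoxy)phenyl]prop-2-en-1-yl}oxy)benzaldehyde
Conditions: Bu4NF (3 equiv), THF, 50 °C; AcOH quench
Reagents that add atoms: none
Why: Fluoride-induced fragmentation of the aryl SEM ether (attack at silicon, loss of ethene and formaldehyde) is eased by the para-formyl phenoxide leaving group and should spare the MOM ether, the allylic ether and the aldehyde.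

Step 7
Reactants: 10 (Z)-but-2-ene-1,4-diol
Product: 11 (2Z)-but-2-ene-1,4-diyl dimethyl dicarbonate
Conditions: ClCO2Me (2.4 equiv), pyridine, CH2Cl2, 0 °C
Reagents that add atoms: methyl chloroformate, COC(=O)Cl
Why: Double O-acylation of a primary diol gives the symmetric metathesis partner that carries the carbonate leaving group.

Step 8
Reactants: 9 4-hydroxy-3-methoxy-5-({(1R)-1-[3-methoxy-4-(methoxymethoxy)phenyl]prop-2-en-1-yl}oxy)benzaldehyde; 11 (2Z)-but-2-ene-1,4-diyl dimethyl dicarbonate
Product: 12 (2E,4R)-4-(5-formyl-2-hydroxy-3-methoxyphenoxy)-4-[3-methoxy-4-(methoxymethoxy)phenyl]but-2-en-1-yl methyl carbonate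
Conditions: 11 (3 equiv), second-generation Hoveyda–Grubbs catalyst (5 mol%), CH2Cl2, 40 °C
Reagents that add atoms: none
Why: Olefin cross-metathesis between the hindered vinyl group of 9, which is slow to homodimerise, and an excess of the symmetric cis-butene dicarbonate should give mainly the (E)-allylic carbonate; any (Z) isomer converges on the same π-allyl complex in step 9, and ruthenium carbenes tolerate the phenol and the aldehyde.

Step 9
Reactants: 12 (2E,4R)-4-(5-formyl-2-hydroxy-3-methoxyphenoxy)-4-[3-methoxy-4-(methoxymethoxy)phenyl]but-2-en-1-yl methyl carbonate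
Product: 13 (2S,3S)-2-ethenyl-8-methoxy-3-[3-methoxy-4-(methoxymethoxy)phenyl]-2,3-dihydro-1,4-benzodioxine-6-carbaldehyde (trans)
Conditions: Pd2(dba)3·CHCl3 (2.5 mol%), DACH-phenyl Trost ligand (7.5 mol%, used as the matched enantiomer), AcOH (1 equiv), CH2Cl2, rt
Reagents that add atoms: none
Why: Zerovalent palladium ionises the allylic methyl carbonate (loss of CO2 and methoxide) to a π-allyl complex over C8', C9' and the outer carbon, and the O4 phenoxide, the only free phenol, attacks C8' anti to the metal. The closest known reaction type is the Tsuji–Trost allylic etherification of phenols, as in the palladium-catalysed formation of 2-vinyl-1,4-benzodioxanes from catechols and butenediyl dicarbonates and in the cyclisation of phenol-tethered allyl carbonates to 2-vinylchromans. The dioxane ring closes 6-exo at the inner allyl terminus; attack at the outer terminus would need an eight-membered ring, so the branched regiochemistry is fixed by ring size. The new centre C8' is controlled by the existing C7': the two π-allyl diastereomers interconvert by π–σ–π through the unsubstituted terminus, closure through a chair-like transition state places guaiacyl and vinyl both equatorial, and re-ionisation of the product allyl aryl ether lets any cis isomer drain to trans, the matched ligand adding to this bias. The selectivity needed is ionisation of the carbonate before the allylic benzylic C7'–O5 ether, which the far better carbonate leaving group, irreversible decarboxylation and room temperature should secure; once the ring is closed C7'–O5 is no longer allylic.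

Step 10
Reactants: 13 (2S,3S)-2-ethenyl-8-methoxy-3-[3-methoxy-4-(methoxymethoxy)phenyl]-2,3-dihydro-1,4-benzodioxine-6-carbaldehyde
Product: 15 (2S,3S)-2,6-bis(hydroxymethyl)-8-methoxy-3-[3-methoxy-4-(methoxymethoxy)phenyl]-2,3-dihydro-1,4-benzodioxine, via trans dialdehyde 14 (not isolated)
Conditions: OsO4 (2 mol%), NaIO4 (4 equiv), 2,6-lutidine (2 equiv), 1,4-dioxane/H2O (3:1), rt; extractive work-up; then NaBH4 (3 equiv), MeOH, 0 °C
Reagents that add atoms: sodium periodate, [Na+].[O-]I(=O)(=O)=O (terminal oxidant; the oxygen is delivered through catalytic osmium tetroxide, O=[Os](=O)(=O)=O)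
Why: Lemieux–Johnson cleavage of the only alkene gives the C9' aldehyde, and immediate borohydride reduction of the crude material converts both aldehydes to alcohols before the α-aryloxy aldehyde can epimerise at C8' (the trans isomer is in any case the more stable).

Step 11
Reactants: 15 (2S,3S)-2,6-bis(hydroxymethyl)-8-methoxy-3-[3-methoxy-4-(methoxymethoxy)phenyl]-2,3-dihydro-1,4-benzodioxine
Product: 16 (2S,3S)-2-(hydroxymethyl)-8-methoxy-3-[3-methoxy-4-(methoxymethoxy)phenyl]-2,3-dihydro-1,4-benzodioxine-6-carbaldehyde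
Conditions: activated MnO2 (15 equiv), CH2Cl2, rt
Reagents that add atoms: none
Why: Manganese dioxide oxidation is selective for the electron-rich benzylic alcohol, so the ring A aldehyde should be restored while the aliphatic C9'–OH stays untouched.

Step 12
Reactants: 16 (2S,3S)-2-(hydroxymethyl)-8-methoxy-3-[3-methoxy-4-(methoxymethoxy)phenyl]-2,3-dihydro-1,4-benzodioxine-6-carbaldehyde
Product: 17 (2E)-3-{(2S,3S)-2-(hydroxymethyl)-8-methoxy-3-[3-methoxy-4-(methoxymethoxy)phenyl]-2,3-dihydro-1,4-benzodioxin-6-yl}prop-2-enal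
Conditions: Ph3P=CHCHO (1.5 equiv), toluene, 90 °C
Reagents that add atoms: (triphenylphosphoranylidene)acetaldehyde, O=CC=P(c1ccccc1)(c1ccccc1)c1ccccc1
Why: Wittig olefination with the stabilised formyl ylide should give the (E)-enal under thermodynamic control and tolerates the free primary alcohol.

Step 13
Reactants: 17 (2E)-3-{(2S,3S)-2-(hydroxymethyl)-8-methoxy-3-[3-methoxy-4-(methoxymethoxy)phenyl]-2,3-dihydro-1,4-benzodioxin-6-yl}prop-2-enal
Product: 18 (7'S,8'S)-nocomtal, (2E)-3-[(2S,3S)-3-(4-hydroxy-3-methoxyphenyl)-2-(hydroxymethyl)-8-methoxy-2,3-dihydro-1,4-benzodioxin-6-yl]prop-2-enal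
Conditions: 2 M aq. HCl/THF (1:4), 45 °C
Reagents that add atoms: none
Why: Acid hydrolysis of the aryl MOM acetal frees the guaiacyl phenol; the trans benzodioxane is the thermodynamic isomer, so reversible benzylic ionisation cannot change the configuration, and the enal and primary alcohol tolerate dilute acid.

**Compound list**

1 | 5-hydroxyvanillin (3,4-dihydroxy-5-methoxybenzaldehyde) | COc1cc(C=O)cc(O)c1O | starting material
2 | 3-hydroxy-5-methoxy-4-{[2-(trimethylsilyl)ethoxy]methoxy}benzaldehyde | COc1cc(C=O)cc(O)c1OCOCC[Si](C)(C)C | intermediate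
3 | methyl ferulate | COc1cc(/C=C/C(=O)OC)ccc1O | starting material
4 | methyl (2E)-3-[3-methoxy-4-(methoxymethoxy)phenyl]prop-2-enoate | COCOc1ccc(/C=C/C(=O)OC)cc1OC | intermediate
5 | (2E)-3-[3-methoxy-4-(methoxymethoxy)phenyl]prop-2-en-1-ol | COCOc1ccc(/C=C/CO)cc1OC | intermediate
6 | (2E)-3-[3-methoxy-4-(methoxymethoxy)phenyl]prop-2-en-1-yl methyl carbonate | COCOc1ccc(/C=C/COC(=O)OC)cc1OC | intermediate
7 | sodium 5-formyl-3-methoxy-2-{[2-(trimethylsilyl)ethoxy]methoxy}phenolate (formed in the flask) | [Na+].[O-]c1cc(C=O)cc(OC)c1OCOCC[Si](C)(C)C | intermediate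
8 | 3-methoxy-5-({(1R)-1-[3-methoxy-4-(methoxymethoxy)phenyl]prop-2-en-1-yl}oxy)-4-{[2-(trimethylsilyl)ethoxy]methoxy}benzaldehyde | COCOc1ccc(cc1OC)[C@H](Oc1cc(C=O)cc(OC)c1OCOCC[Si](C)(C)C)C=C | intermediate
9 | 4-hydroxy-3-methoxy-5-({(1R)-1-[3-methoxy-4-(methoxymethoxy)phenyl]prop-2-en-1-yl}oxy)benzaldehyde | COCOc1ccc(cc1OC)[C@H](Oc1cc(C=O)cc(OC)c1O)C=C | intermediate
10 | (Z)-but-2-ene-1,4-diol | OC/C=C\CO | starting material
11 | (2Z)-but-2-ene-1,4-diyl dimethyl dicarbonate | COC(=O)OC/C=C\COC(=O)OC | intermediate
12 | (2E,4R)-4-(5-formyl-2-hydroxy-3-methoxyphenoxy)-4-[3-methoxy-4-(methoxymethoxy)phenyl]but-2-en-1-yl methyl carbonate | COCOc1ccc(cc1OC)[C@H](Oc1cc(C=O)cc(OC)c1O)/C=C/COC(=O)OC | intermediate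
13 | (2S,3S)-2-ethenyl-8-methoxy-3-[3-methoxy-4-(methoxymethoxy)phenyl]-2,3-dihydro-1,4-benzodioxine-6-carbaldehyde (trans) | COCOc1ccc(cc1OC)[C@@H]2Oc3cc(C=O)cc(OC)c3O[C@H]2C=C | intermediate
14 | trans-8-methoxy-3-[3-methoxy-4-(methoxymethoxy)phenyl]-2,3-dihydro-1,4-benzodioxine-2,6-dicarbaldehyde, formally (2R,3S), same spatial arrangement as 13 (formed in the flask) | COCOc1ccc(cc1OC)[C@@H]2Oc3cc(C=O)cc(OC)c3O[C@H]2C=O | intermediate
15 | (2S,3S)-2,6-bis(hydroxymethyl)-8-methoxy-3-[3-methoxy-4-(methoxymethoxy)phenyl]-2,3-dihydro-1,4-benzodioxine | COCOc1ccc(cc1OC)[C@@H]2Oc3cc(CO)cc(OC)c3O[C@H]2CO | intermediate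
16 | (2S,3S)-2-(hydroxymethyl)-8-methoxy-3-[3-methoxy-4-(methoxymethoxy)phenyl]-2,3-dihydro-1,4-benzodioxine-6-carbaldehyde | COCOc1ccc(cc1OC)[C@@H]2Oc3cc(C=O)cc(OC)c3O[C@H]2CO | intermediate
17 | (2E)-3-{(2S,3S)-2-(hydroxymethyl)-8-methoxy-3-[3-methoxy-4-(methoxymethoxy)phenyl]-2,3-dihydro-1,4-benzodioxin-6-yl}prop-2-enal | COCOc1ccc(cc1OC)[C@@H]2Oc3cc(/C=C/C=O)cc(OC)c3O[C@H]2CO | intermediate
18 | (7'S,8'S)-nocomtal | COc1cc([C@@H]2Oc3cc(/C=C/C=O)cc(OC)c3O[C@H]2CO)ccc1O | target

**Step count**

Total step count: 13.
Longest linear sequence: 11 steps (3 to 18 through steps 2, 3, 4, 5, 6, 8, 9, 10, 11, 12 and 13).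

**Steps most likely to fail**

Step 9. Zerovalent palladium may ionise the allylic benzylic C7'–O5 ether in competition with the carbonate, eroding the C7' configuration, or the π-allyl diastereomers may close before they equilibrate, giving weak control at C8'. Fallback: setting out from phenol 9, iodoetherification (I2, NaHCO3, MeCN, 0 °C) would form the same O4–C8' bond 6-exo and should give the trans iodomethyl benzodioxane F4. Displacement of iodide with CsOAc in DMF would give the acetate F5, and K2CO3 in MeOH would release hydroxy aldehyde 16, where the route is rejoined (steps 8 to 11 are then not needed).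

Step 5. The ortho-alkoxy aryloxide may attack slowly, and the electron-rich branched ether may re-ionise on the catalyst and drift to the linear isomer or lose enantiomeric purity. Fallback: setting out from allylic alcohol 5 and phenol 2, Sharpless asymmetric epoxidation of 5 (Ti(OiPr)4, D-(−)-diisopropyl tartrate, t-BuOOH, 4 Å sieves, CH2Cl2, −20 °C) would give the (2R,3R)-epoxy alcohol F1, to be used crude because it is acid-sensitive. Opening by the phenoxide of 2 (NaOH, H2O/1,4-dioxane, 60 °C) at the benzylic carbon with inversion would give the (2R,3S)-diol F2. Thiocarbonyldiimidazole would convert it to the cyclic thionocarbonate F3, and Corey–Winter olefination (P(OMe)3, 110 °C) would give vinyl ether 8, where the route is rejoined.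

Step 12. The product enal may react a second time with the ylide (over-homologation to the dienal), and the electron-rich aldehyde may react sluggishly. Fallback: setting out from aldehyde 16, Horner–Wadsworth–Emmons olefination with triethyl phosphonoacetate (LiCl, DBU, MeCN) would give the ethyl (E)-enoate F6. Reduction with i-Bu2AlH (CH2Cl2, −78 °C) would give the allylic alcohol F7, and MnO2 would oxidise only the allylic alcohol to enal 17, where the route is rejoined.

**Further compounds**

F1 | step 5 | {(2R,3R)-3-[3-methoxy-4-(methoxymethoxy)phenyl]oxiran-2-yl}methanol | OC[C@H]1O[C@@H]1c1ccc(OCOC)c(OC)c1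
F2 | step 5 | (2R,3S)-3-(5-formyl-3-methoxy-2-{[2-(trimethylsilyl)ethoxy]methoxy}phenoxy)-3-[3-methoxy-4-(methoxymethoxy)phenyl]propane-1,2-diol | COCOc1ccc(cc1OC)[C@H](Oc1cc(C=O)cc(OC)c1OCOCC[Si](C)(C)C)[C@H](O)CO
F3 | step 5 | 3-methoxy-5-({(S)-[3-methoxy-4-(methoxymethoxy)phenyl][(4R)-2-thioxo-1,3-dioxolan-4-yl]methyl}oxy)-4-{[2-(trimethylsilyl)ethoxy]methoxy}benzaldehyde | COCOc1ccc(cc1OC)[C@H](Oc1cc(C=O)cc(OC)c1OCOCC[Si](C)(C)C)[C@H]1COC(=S)O1
F4 | step 9 | trans-2-(iodomethyl)-8-methoxy-3-[3-methoxy-4-(methoxymethoxy)phenyl]-2,3-dihydro-1,4-benzodioxine-6-carbaldehyde, formally (2R,3S) | COCOc1ccc(cc1OC)[C@@H]2Oc3cc(C=O)cc(OC)c3O[C@H]2CI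
F5 | step 9 | {(2S,3S)-6-formyl-8-methoxy-3-[3-methoxy-4-(methoxymethoxy)phenyl]-2,3-dihydro-1,4-benzodioxin-2-yl}methyl acetate | COCOc1ccc(cc1OC)[C@@H]2Oc3cc(C=O)cc(OC)c3O[C@H]2COC(C)=O
F6 | step 12 | ethyl (2E)-3-{(2S,3S)-2-(hydroxymethyl)-8-methoxy-3-[3-methoxy-4-(methoxymethoxy)phenyl]-2,3-dihydro-1,4-benzodioxin-6-yl}prop-2-enoate | COCOc1ccc(cc1OC)[C@@H]2Oc3cc(/C=C/C(=O)OCC)cc(OC)c3O[C@H]2CO
F7 | step 12 | (2E)-3-{(2S,3S)-2-(hydroxymethyl)-8-methoxy-3-[3-methoxy-4-(methoxymethoxy)phenyl]-2,3-dihydro-1,4-benzodioxin-6-yl}prop-2-en-1-ol | COCOc1ccc(cc1OC)[C@@H]2Oc3cc(/C=C/CO)cc(OC)c3O[C@H]2CO
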